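The numbers in the tables stem from a simulated flask for substances that don't exist.

**The task.** Fraction of the charge per minute is the unit I reckon in, for these flasks and readings.

| flask | electrophile | nucleophile | solid base | remark | time |
|---|---|---|---|---|---|
| north | 0.017 M | 1.1 equiv | 1 equiv | run made earlier |  |
| south-west | 0.017 M | 2.1 equiv | 1 equiv | run made earlier |  |
| Monday's | 0.017 M | 3.00 equiv | 1.00 equiv |  | 80 min |
| Tuesday's | 0.017 M | 1.50 equiv | 1.00 equiv |  | 80 min |

- north (time / min: electrophile / %, product / %): 5.00: 96.5, 2.4; 6.00: 96.5, 4.7; 10.0: 94.2, 4.8; 15.0: 91.2, 11.3; 25.0: 85.0, 15.9; 40.0: 76.4, 23.1; 60.0: 71.6, 28.7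
- south-west (time / min: electrophile / %, product / %): 5.00: 93.0, 5.2; 6.00: 91.7, 7.5; 10.0: 86.7, 12.7; 15.0: 82.7, 17.9; 25.0: 73.9, 25.1; 40.0: 60.6, 39.5; 60.0: 51.3, 49.5

(each reading ± 1 percentage point)

- solid base is a solid; its amount is given per volume of the solution
- at the start none of the solid base is in solution

- part of the electrophile that has reacted at the end, Monday's
- part of the electrophile that has reacted at the end, Tuesday's
- what raising the equivalents of nucleophile from its lowest to its highest value here does to the part of the electrophile that has reacted (changes below 5 percentage points count as none) (it rises / no change / it falls)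

**The balance.** I count in fractions of the electrophile charged, with q the equivalents of nucleophile, and the electrophile is the limiting reagent against the nucleophile. If each electrophile lost takes one nucleophile, the loss per minute is κ times the electrophile left times the nucleophile left. Integrating this and putting in the last reading of each run, I read 0.00590 min⁻¹ from the north run and 0.00612 min⁻¹ from the south-west run. Their mean, 0.00601 min⁻¹, a reading that carries the scatter of those points, is the charge clock κ, the fractional loss per minute with one full charge each of electrophile and nucleophile.

**The curve.** On this balance I reckon that Monday's electrophile starts down at κq, 0.0180 min⁻¹, and crosses the product at 42.5 min, where the slope has eased to 0.00751 min⁻¹. At 80 min I reckon 70.8 % reacted in Monday's flask, on a curve that by this balance levels at 100 % reacted with 2.00 fractions of nucleophile over. Tuesday's starts at 0.00901 min⁻¹, and its crossing, at 95.7 min, lies later than the end, so I stop at 44.9 %. Monday's stands higher than Tuesday's by 26 percentage points.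

**The forecast.** It says 72 % for Monday's and 46 % for Tuesday's, and of the trend: it rises. Its ground is this: “The electrophile's decay fits a simple second-order law, first order in both electrophile and nucleophile.” Its clock of 0.0063 per min stands against my 0.00601 min⁻¹, and its figures stand above mine.

**The flasks.** Monday's gives 71.5 % and Tuesday's 46.6 %; the trend is: it rises, by 25 points.

    electrophile + nucleophile → acid set free + product (k = 0.00632 L mol⁻¹ s⁻¹)
    nucleophile + acid set free ⇌ protonated nucleophile, settled at all times (K = 549 L mol⁻¹)
    acid set free + free base ⇌ salt of the base, settled at all times (K = 3.20 × 10⁵ L mol⁻¹)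
    solid base ⇌ free base, rate k4*(cs4 - [free base]) while solid is left; crystals form when [free base] > cs4 (solubility = 9.30 mM, k = 2.58 × 10⁻⁴ s⁻¹)

**Dilute neighbour.** Take Monday's flask with the electrophile cut to 0.0068 M, equivalents held. Scaling the clock with the charge gives 0.00240 min⁻¹, and the same balance at 80 min gives 41.3 % reacted. That neighbour gives 43.3 % reacted, with 56.7 % of its electrophile still there at 80.0 min.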